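The route cuts the fully substituted carbocycle of the chromanone core (C4a, C5, C6, C7, C8, C8a) at C4a–C8a and C5–C6. The key step exploits the alternating oxygen pattern at C5, C7 and C8a. It is a Danheiser benzannulation: a 3-siloxycyclobutenone carrying the cyclobutylmethyl and phenylpropanoate arms opens to a vinylketene, which takes up a siloxyalkyne carrying C2–C4. One thermal operation makes both bonds and delivers the hexasubstituted arene with only the C8a hydroxyl free. That phenol then closes the pyranone ring by Mitsunobu inversion. A ligand-controlled dearomative prenylation at C6 sets the quaternary centre.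

Key step: step 13

Assumption: the catalyst antipode written in step 5 is taken to give the drawn configuration (otherwise the pseudoenantiomeric catalyst is used), step 18 is written for the ligand antipode that gives 6R, and the target is drawn as its C4-enol tautomer; chromanone numbering (O1, C2, C3, C4, C4a, C5–C8, C8a) is used throughout.

Step 1
Reactants: 1 (−)-α-pinene
Product: 2 cis-pinonic acid [2-((1R,3R)-3-acetyl-2,2-dimethylcyclobutyl)acetic acid]
Conditions: RuCl3·xH2O (2 mol %), NaIO4 (4 equiv), EtOAc/MeCN/H2O, 0 °C to rt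
Reagents that add atoms: sodium periodate, [Na+].[O-]I(=O)(=O)=O
Why: Oxidative alkene cleavage by ruthenium tetroxide generated in situ cuts only the trisubstituted C2=C3 bond into methyl ketone and carboxylic acid, and the two ring-fusion stereocentres of 1 are carried over unchanged as the cis-1,3 pair of the cyclobutane.

Step 2
Reactants: 2 cis-pinonic acid
Product: 3 methyl cis-pinonate
Conditions: MeI, K2CO3, DMF, rt
Reagents that add atoms: iodomethane, CI
Why: SN2 O-methylation of the carboxylate under weakly basic conditions gives the ester needed for step 4 without enolising the epimerisable centre next to the ketone.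

Step 3
Reactants: 3 methyl cis-pinonate
Product: 4 methyl 2-[(1R,3S)-2,2-dimethyl-3-(prop-1-en-2-yl)cyclobutyl]acetate
Conditions: Ph3PCH3Br, KN(SiMe3)2, THF, −78 to 0 °C
Reagents that add atoms: methyltriphenylphosphonium bromide, C[P+](c1ccccc1)(c1ccccc1)c1ccccc1.[Br-]
Why: Wittig methylenation is chemoselective for the ketone over the ester, and the preformed ylide at low temperature should add faster than it enolises, so the cis relationship is kept.

Step 4
Reactants: 4 isopropenyl ester
Product: 6 silyl ynol ether of the cyclobutane arm [1-(triisopropylsiloxy)-3-((1R,3S)-2,2-dimethyl-3-isopropenylcyclobutyl)prop-1-yne], via lithium ynolate 5 (not isolated)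
Conditions: CH2Br2, lithium 2,2,6,6-tetramethylpiperidide (2.2 equiv), THF, −78 °C; n-BuLi, −78 °C to rt; iPr3SiCl, −78 to 0 °C
Reagents that add atoms: dibromomethane, BrCBr; chlorotriisopropylsilane, CC(C)[Si](Cl)(C(C)C)C(C)C
Why: Kowalski ester homologation (addition of LiCHBr2, enolisation, bromine–lithium exchange and 1,2-shift of the alkyl group) gives ynolate 5, which the bulky silyl chloride traps on oxygen, while no stereocentre is touched.

Step 5
Reactants: 7 3-phenylglutaric anhydride
Product: 8 (S)-5-methoxy-5-oxo-3-phenylpentanoic acid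
Conditions: MeOH (10 equiv), quinidine-derived 9-amino-9-deoxy-epi-cinchona 3,5-bis(trifluoromethyl)benzenesulfonamide (10 mol %), MTBE, rt
Reagents that add atoms: methanol, CO
Why: Organocatalytic desymmetrising alcoholysis of a prochiral cyclic anhydride: the bifunctional cinchona sulfonamide binds the anhydride by hydrogen bonds and delivers methanol by general-base catalysis to one enantiotopic carbonyl, which sets the benzylic stereocentre as S.

Step 6
Reactants: 8 (S)-hemiester; 6 silyl ynol ether of the cyclobutane arm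
Product: 11 3-siloxycyclobutenone (2-cyclobutylmethyl; 4-[(1-phenyl-2-methoxycarbonyl)ethyl]; mixture at ring C4), via acid chloride 9 (not isolated), via aldoketene 10 (not isolated)
Conditions: (COCl)2, cat. DMF, CH2Cl2, 0 °C, concentrate; slow addition to 6 and Et3N, toluene, rt to 40 °C
Reagents that add atoms: none
Why: Acid chloride formation, dehydrochlorination to the aldoketene and thermal ketene–ynol ether [2+2] cycloaddition (ketene carbonyl carbon to the nucleophilic alkyne carbon) give the 3-siloxycyclobutenone, whose new ring stereocentre is formed as a mixture that is of no consequence because it becomes sp2 in step 13.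

Step 7
Reactants: 12 methyl (S)-3-hydroxybutanoate
Product: 13 methyl (2S,3S)-3-hydroxy-2-methylbutanoate
Conditions: LiN(iPr)2 (2.2 equiv), THF, −78 to −20 °C; MeI, DMPU, −78 to 0 °C; then AcOH
Reagents that add atoms: iodomethane, CI
Why: Fráter–Seebach alkylation: the lithium-chelated dianion is methylated on the face opposite to the C3 methyl group, which sets C2 as S (anti to the hydroxyl).

Step 8
Reactants: 13 anti hydroxy ester
Product: 14 methyl (2S,3S)-2-methyl-3-(triethylsiloxy)butanoate
Conditions: Et3SiCl, imidazole, CH2Cl2, 0 °C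
Reagents that add atoms: chlorotriethylsilane, CC[Si](Cl)(CC)CC
Why: Standard silylation masks the alcohol as a triethylsilyl ether that survives organometallic reagents and heat but leaves under mild fluoride conditions.

Step 9
Reactants: 14 silyl ether ester
Product: 15 (2S,3S)-2-methyl-3-(triethylsiloxy)butanal
Conditions: iBu2AlH, CH2Cl2, −78 °C; aqueous work-up
Reagents that add atoms: none
Why: Partial ester reduction with iBu2AlH stops at the tetrahedral aluminate at −78 °C and releases the aldehyde only on work-up, so the α-stereocentre is not epimerised.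

Step 10
Reactants: 15 aldehyde
Product: 16 propargylic alcohol (4-methyl-5-(triethylsiloxy)hex-1-yn-3-ol; methyl- and siloxy-bearing centres as in 15; carbinol centre as a mixture)
Conditions: HC≡CMgBr, THF, −78 to 0 °C; aq NH4Cl
Reagents that add atoms: ethynylmagnesium bromide, C#C[Mg]Br
Why: Grignard 1,2-addition installs the two alkyne carbons (future C4a and C5), and the new carbinol centre may form as a mixture because it is oxidised to the C4 ketone in step 15.

Step 11
Reactants: 16 propargylic alcohol
Product: 17 bis(triethylsilyl) ether of the terminal alkyne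
Conditions: Et3SiCl, imidazole, DMF, rt
Reagents that add atoms: chlorotriethylsilane, CC[Si](Cl)(CC)CC
Why: Standard silylation removes the last acidic O–H, so that neither the ynolate chemistry of step 12 nor the ketenes of step 13 are quenched.

Step 12
Reactants: 17 terminal alkyne
Product: 19 silyl ynol ether carrying C2–C4 [1-(triisopropylsiloxy)-3,5-bis(triethylsiloxy)-4-methylhex-1-yne], via lithium ynolate 18 (not isolated)
Conditions: n-BuLi, THF, −78 °C; t-BuOOLi (from t-BuOOH and LiN(SiMe3)2), −78 to 0 °C; iPr3SiOTf, −78 °C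
Reagents that add atoms: tert-butyl hydroperoxide, CC(C)(C)OO; triisopropylsilyl trifluoromethanesulfonate, CC(C)[Si](OS(=O)(=O)C(F)(F)F)(C(C)C)C(C)C
Why: Electrophilic oxygenation of the lithium acetylide by lithium tert-butyl peroxide gives ynolate 18, and the bulky silyl triflate traps it on oxygen (the known route from terminal alkynes to silyl ynol ethers).

Step 13
Reactants: 11 3-siloxycyclobutenone; 19 silyl ynol ether carrying C2–C4
Product: 23 hexasubstituted phenol (C8a–OH free; C5 and C7 as triisopropylsilyl ethers), via vinylketene 20 (not isolated), via vinylcyclobutenone 21 (not isolated), via dienylketene 22 (not isolated)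
Conditions: 19 (1.3 equiv), toluene (0.5 M), argon, sealed tube, 80 °C then 110 °C
Reagents that add atoms: none
Why: Heating opens 11 by conrotatory 4π electrocyclic cleavage of its C(=O)–C(sp3) bond to vinylketene 20, and the polarised ynol ether 19 adds across the ketene C=C in a regiospecific [2+2] (nucleophilic alkyne carbon to the ketene carbonyl carbon = C4a–C8a, siloxy-bearing alkyne carbon to the ketene α-carbon = C5–C6), so both ring bonds are made in this one event to give 21. A second 4π opening cuts the old C8a–C6 bond of 21 to give dienylketene 22, whose disrotatory 6π electrocyclisation (C8a–C8) closes the six-membered carbocycle, and tautomerisation gives phenol 23. The closest known reaction is the Danheiser benzannulation in its siloxyalkyne/3-siloxycyclobutenone form, which is an established entry to resorcinol and phloroglucinol ethers. One ring is closed, by electrocyclisation; no lasting stereocentre is created (the quaternary C6 of 21 and the ring C4 of 11 are transient), and the existing stereocentres are remote from all reacting atoms and see only neutral thermal conditions. The selectivity needed is regiochemical and is secured by the ynol ether polarisation, while a silyl shift between the two oxygens of 11 is harmless because either carbonyl-type carbon leads to the same arene. The cascade leaves only the C8a oxygen unprotected, which is what later directs pyranone closure to C8a and not to C5.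

Step 14
Reactants: 23 hexasubstituted phenol
Product: 24 phenol diol (C4 and C2 hydroxyls free; aryl silyl ethers kept)
Conditions: HF·pyridine, pyridine, THF, 0 °C; used directly
Reagents that add atoms: none
Why: Acid-buffered fluoride desilylation is selective because secondary alkyl triethylsilyl ethers cleave far faster than hindered aryl triisopropylsilyl ethers under these conditions.

Step 15
Reactants: 24 phenol diol
Product: 25 ortho-hydroxyaryl β-hydroxy ketone
Conditions: activated MnO2, CH2Cl2, rt
Reagents that add atoms: none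
Why: MnO2 oxidation is selective for the benzylic (ortho-hydroxybenzylic) carbinol over the aliphatic C2 alcohol and removes the stereorandom centre.

Step 16
Reactants: 25 ortho-hydroxyaryl β-hydroxy ketone
Product: 26 (2R,3S)-cis-2,3-dimethylchroman-4-one with C5 and C7 triisopropylsilyl ethers
Conditions: PPh3, DIAD, toluene, 0 °C to rt
Reagents that add atoms: none
Why: Intramolecular Mitsunobu etherification: the only free phenol (C8a–OH) displaces the activated C2 oxygen in a 6-exo-tet SN2 closure with inversion (S to R), which turns the anti aldol array into the cis-2,3-dimethylchromanone.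

Step 17
Reactants: 26 bis-silylated chromanone
Product: 27 5,7-dihydroxychromanone methyl ester
Conditions: Bu4NF, AcOH (1:1), THF, 0 °C; used at once
Reagents that add atoms: none
Why: Fluoride cleaves both aryl silyl ethers, and the acetic acid buffer keeps the medium from epimerising C3 or opening the pyranone by retro-oxa-Michael reaction.

Step 18
Reactants: 27 5,7-dihydroxychromanone methyl ester
Product: 28 methyl ester of the target (C6 quaternary, R)
Conditions: Pd2(dba)3·CHCl3 (2.5 mol %), DACH-phenyl Trost ligand (7.5 mol %) of the handedness that delivers (6R)-28, prenyl methyl carbonate (1.05 equiv), CH2Cl2, 0 °C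
Reagents that add atoms: methyl 3-methylbut-2-en-1-yl carbonate, COC(=O)OCC=C(C)C
Why: Tsuji–Trost asymmetric allylic alkylation run as a dearomatisation: methoxide set free from the carbonate deprotonates the phenol, C6 (between two oxygen-bearing carbons, the site alkylated in the formation of hop β-acids) attacks the unsubstituted terminus of the π-prenyl complex formed from zerovalent palladium, and the chiral pocket of the ligand selects the face of the flat nucleophile and thus sets C6 as R.

Step 19
Reactants: 28 methyl ester of the target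
Product: 29 CNP0328119.1
Conditions: LiOH, THF/MeOH/H2O, 0 °C to rt; then 1 M HCl to pH 3 at 0 °C
Reagents that add atoms: lithium hydroxide, [Li+].[OH-]
Why: Saponification of the methyl ester: the β-triketone is present as its enolate, which shields C3 from deprotonation and the ring from retro-Claisen cleavage, and mild acidification gives the free acid in its C4-enol form.

Compound list
1 | (−)-α-pinene, (1S,5S)-2,6,6-trimethylbicyclo[3.1.1]hept-2-ene | CC1=CC[C@H]2C[C@@H]1C2(C)C | starting material
2 | cis-pinonic acid, 2-[(1R,3R)-3-acetyl-2,2-dimethylcyclobutyl]acetic acid | CC(=O)[C@@H]1C[C@H](CC(=O)O)C1(C)C | intermediate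
3 | methyl 2-[(1R,3R)-3-acetyl-2,2-dimethylcyclobutyl]acetate | CC(=O)[C@@H]1C[C@H](CC(=O)OC)C1(C)C | intermediate
4 | methyl 2-[(1R,3S)-2,2-dimethyl-3-(prop-1-en-2-yl)cyclobutyl]acetate | C=C(C)[C@@H]1C[C@H](CC(=O)OC)C1(C)C | intermediate
5 | lithium 3-[(1R,3S)-2,2-dimethyl-3-(prop-1-en-2-yl)cyclobutyl]prop-1-yn-1-olate | [Li+].[O-]C#CC[C@H]1C[C@@H](C(C)=C)C1(C)C | intermediate
6 | 1-(triisopropylsiloxy)-3-[(1R,3S)-2,2-dimethyl-3-(prop-1-en-2-yl)cyclobutyl]prop-1-yne | CC(C)[Si](OC#CC[C@H]1C[C@@H](C(C)=C)C1(C)C)(C(C)C)C(C)C | intermediate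
7 | 3-phenylglutaric anhydride | O=C1CC(CC(=O)O1)c1ccccc1 | starting material
8 | (S)-5-methoxy-5-oxo-3-phenylpentanoic acid | OC(=O)C[C@@H](CC(=O)OC)c1ccccc1 | intermediate
9 | acid chloride of 8 (benzylic centre unchanged) | ClC(=O)C[C@@H](CC(=O)OC)c1ccccc1 | intermediate
10 | aldoketene from 9, methyl 5-oxo-3-phenylpent-4-enoate (benzylic centre unchanged) | O=C=C[C@@H](CC(=O)OC)c1ccccc1 | intermediate
11 | methyl 3-{3-[((1R,3S)-2,2-dimethyl-3-isopropenylcyclobutyl)methyl]-4-oxo-2-(triisopropylsiloxy)cyclobut-2-en-1-yl}-3-phenylpropanoate (benzylic centre as in 8; ring sp3 centre as a mixture) | O=C1C(C[C@H]2C[C@@H](C(C)=C)C2(C)C)=C(O[Si](C(C)C)(C(C)C)C(C)C)C1[C@@H](CC(=O)OC)c3ccccc3 | intermediate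
12 | methyl (S)-3-hydroxybutanoate | C[C@H](O)CC(=O)OC | starting material
13 | methyl (2S,3S)-3-hydroxy-2-methylbutanoate | C[C@H](O)[C@H](C)C(=O)OC | intermediate
14 | methyl (2S,3S)-2-methyl-3-(triethylsiloxy)butanoate | C[C@H](O[Si](CC)(CC)CC)[C@H](C)C(=O)OC | intermediate
15 | (2S,3S)-2-methyl-3-(triethylsiloxy)butanal | C[C@H](O[Si](CC)(CC)CC)[C@H](C)C=O | intermediate
16 | 4-methyl-5-(triethylsiloxy)hex-1-yn-3-ol (C4, C5 as in 15; C3 mixture) | C[C@H](O[Si](CC)(CC)CC)[C@H](C)C(O)C#C | intermediate
17 | 4-methyl-3,5-bis(triethylsiloxy)hex-1-yne (C4, C5 as in 15; C3 mixture) | C[C@H](O[Si](CC)(CC)CC)[C@H](C)C(O[Si](CC)(CC)CC)C#C | intermediate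
18 | lithium ynolate of 17 | [Li+].[O-]C#CC(O[Si](CC)(CC)CC)[C@@H](C)[C@H](C)O[Si](CC)(CC)CC | intermediate
19 | 1-(triisopropylsiloxy)-4-methyl-3,5-bis(triethylsiloxy)hex-1-yne (C4, C5 as in 15; C3 mixture) | CC(C)[Si](OC#CC(O[Si](CC)(CC)CC)[C@@H](C)[C@H](C)O[Si](CC)(CC)CC)(C(C)C)C(C)C | intermediate
20 | vinylketene from ring opening of 11 | O=C=C(C[C@H]1C[C@@H](C(C)=C)C1(C)C)C(O[Si](C(C)C)(C(C)C)C(C)C)=C[C@@H](CC(=O)OC)c2ccccc2 | intermediate
21 | 4-vinylcyclobutenone, [2+2] adduct of 20 and 19 | O=C1C(C(O[Si](CC)(CC)CC)[C@@H](C)[C@H](C)O[Si](CC)(CC)CC)=C(O[Si](C(C)C)(C(C)C)C(C)C)C1(C[C@H]2C[C@@H](C(C)=C)C2(C)C)C(O[Si](C(C)C)(C(C)C)C(C)C)=C[C@@H](CC(=O)OC)c3ccccc3 | intermediate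
22 | dienylketene from ring opening of 21 | O=C=C(C(O[Si](CC)(CC)CC)[C@@H](C)[C@H](C)O[Si](CC)(CC)CC)C(O[Si](C(C)C)(C(C)C)C(C)C)=C(C[C@H]2C[C@@H](C(C)=C)C2(C)C)C(O[Si](C(C)C)(C(C)C)C(C)C)=C[C@@H](CC(=O)OC)c3ccccc3 | intermediate
23 | hexasubstituted phenol: free OH (future C8a), 1,3-bis(triethylsiloxy)-2-methylbutyl arm (C4a), OSi(iPr)3 (C5), cyclobutylmethyl (C6), OSi(iPr)3 (C7), (S)-CH(Ph)CH2CO2Me (C8) | Oc1c(C(O[Si](CC)(CC)CC)[C@@H](C)[C@H](C)O[Si](CC)(CC)CC)c(O[Si](C(C)C)(C(C)C)C(C)C)c(C[C@H]2C[C@@H](C(C)=C)C2(C)C)c(O[Si](C(C)C)(C(C)C)C(C)C)c1[C@@H](CC(=O)OC)c3ccccc3 | intermediate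
24 | phenol diol from 23 (both triethylsilyl groups removed) | Oc1c(C(O)[C@@H](C)[C@H](C)O)c(O[Si](C(C)C)(C(C)C)C(C)C)c(C[C@H]2C[C@@H](C(C)=C)C2(C)C)c(O[Si](C(C)C)(C(C)C)C(C)C)c1[C@@H](CC(=O)OC)c3ccccc3 | intermediate
25 | ortho-hydroxyaryl (2S,3S)-3-hydroxy-2-methylbutanoyl ketone | Oc1c(C(=O)[C@@H](C)[C@H](C)O)c(O[Si](C(C)C)(C(C)C)C(C)C)c(C[C@H]2C[C@@H](C(C)=C)C2(C)C)c(O[Si](C(C)C)(C(C)C)C(C)C)c1[C@@H](CC(=O)OC)c3ccccc3 | intermediate
26 | (2R,3S)-2,3-dimethyl-5,7-bis(triisopropylsiloxy)chroman-4-one with C6 cyclobutylmethyl and C8 (S)-CH(Ph)CH2CO2Me | O=C1[C@@H](C)[C@@H](C)Oc2c1c(O[Si](C(C)C)(C(C)C)C(C)C)c(C[C@H]3C[C@@H](C(C)=C)C3(C)C)c(O[Si](C(C)C)(C(C)C)C(C)C)c2[C@@H](CC(=O)OC)c4ccccc4 | intermediate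
27 | (2R,3S)-5,7-dihydroxy-2,3-dimethylchroman-4-one with C6 cyclobutylmethyl and C8 (S)-CH(Ph)CH2CO2Me | O=C1[C@@H](C)[C@@H](C)Oc2c1c(O)c(C[C@H]3C[C@@H](C(C)=C)C3(C)C)c(O)c2[C@@H](CC(=O)OC)c4ccccc4 | intermediate
28 | methyl ester of the target (2R,3S,6R; side chain S) | C=C(C)[C@@H]1C[C@H](C[C@@]2(CC=C(C)C)C(=O)C3=C(O)[C@@H](C)[C@@H](C)OC3=C([C@@H](CC(=O)OC)c3ccccc3)C2=O)C1(C)C | intermediate
29 | CNP0328119.1, (3S)-3-[(2R,3S,6R)-6-{[(1R,3S)-2,2-dimethyl-3-(prop-1-en-2-yl)cyclobutyl]methyl}-4-hydroxy-2,3-dimethyl-6-(3-methylbut-2-enyl)-5,7-dioxo-2,3-dihydrochromen-8-yl]-3-phenylpropanoic acid | C=C(C)[C@@H]1C[C@H](C[C@@]2(CC=C(C)C)C(=O)C3=C(O)[C@@H](C)[C@@H](C)OC3=C([C@@H](CC(=O)O)c3ccccc3)C2=O)C1(C)C | target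

Total step count: 19. Longest linear sequence: 13 steps (steps 7–12, then 13–19).

Steps most likely to fail

Step 13. The bimolecular [2+2] must join two fully substituted carbons flanked by triisopropylsiloxy groups and a branched propargylic centre. Capture of vinylketene 20 by 19 may therefore be outrun by ketene dimerisation, by acylation of the product phenol or by loss of the vinylogous silyl ester. The fallback sets out from 11 and runs the same cascade with the unbranched ketenophile (triisopropylsiloxy)ethyne F1, made from lithium acetylide by the oxidation and silylation of step 12. This should give the C4a-unsubstituted phenol F2. The C4–C4a bond is then made separately by ortho-specific hydroxyalkylation of the bromomagnesium phenolate of F2 (EtMgBr, CH2Cl2) with aldehyde 15, through a chelated six-membered transition state, to give the benzylic alcohol F3. HF·pyridine removes its single triethylsilyl group, and the route is rejoined at 24.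

Step 18. The flat C6 nucleophile may be discriminated poorly by the ligand. O-prenylation or attack at the tertiary allyl terminus may also compete. The fallback sets out from 27 and separates the setting of the stereocentre from the building of the prenyl group. Dearomatising allylic alkylation with allyl methyl carbonate uses a small, symmetrical π-allyl partner that has no regiochemical ambiguity and sits deeper in the ligand pocket, and with ligand of the appropriate hand it should give the C6-allyl compound F4. Cross metathesis of F4 with 2-methyl-2-butene (second-generation Hoveyda–Grubbs catalyst, CH2Cl2, 40 °C) converts the allyl group into prenyl, while the 1,1-disubstituted isopropenyl group stays a spectator. The route is rejoined at 28.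

Step 16. The Mitsunobu betaine may deprotonate C3 of the β-hydroxy ketone. The result would be E1cB loss of the activated C2 oxygen, then unselective re-addition that scrambles C2 and C3, instead of SN2 closure. The fallback sets out from 23 and closes the ring before the ketone exists, so that no acidic C3–H is present. Selective solvolysis of the less hindered C2 triethylsilyl ether (PPTS, EtOH, −10 °C) gives the mono-silyl phenol alcohol F5. Mitsunobu closure with inversion gives the 4-(triethylsiloxy)chroman F6, and HF·pyridine gives the chroman-4-ol F7. MnO2 oxidation then rejoins the route at 26.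

Further compounds
F1 | step 13 | (triisopropylsiloxy)ethyne | C#CO[Si](C(C)C)(C(C)C)C(C)C
F2 | step 13 | pentasubstituted phenol lacking the C4a arm | Oc1cc(O[Si](C(C)C)(C(C)C)C(C)C)c(C[C@H]2C[C@@H](C(C)=C)C2(C)C)c(O[Si](C(C)C)(C(C)C)C(C)C)c1[C@@H](CC(=O)OC)c3ccccc3
F3 | step 13 | ortho-hydroxyalkylation product of F2 and 15 (C4 carbinol free, C2 triethylsilyl ether) | Oc1c(C(O)[C@@H](C)[C@H](C)O[Si](CC)(CC)CC)c(O[Si](C(C)C)(C(C)C)C(C)C)c(C[C@H]2C[C@@H](C(C)=C)C2(C)C)c(O[Si](C(C)C)(C(C)C)C(C)C)c1[C@@H](CC(=O)OC)c3ccccc3
F4 | step 18 | C6-allyl analogue of 28 | C=C(C)[C@@H]1C[C@H](C[C@@]2(CC=C)C(=O)C3=C(O)[C@@H](C)[C@@H](C)OC3=C([C@@H](CC(=O)OC)c3ccccc3)C2=O)C1(C)C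
F5 | step 16 | phenol with free C2 hydroxyl and C4 triethylsilyl ether | Oc1c(C(O[Si](CC)(CC)CC)[C@@H](C)[C@H](C)O)c(O[Si](C(C)C)(C(C)C)C(C)C)c(C[C@H]2C[C@@H](C(C)=C)C2(C)C)c(O[Si](C(C)C)(C(C)C)C(C)C)c1[C@@H](CC(=O)OC)c3ccccc3
F6 | step 16 | cis-2,3-dimethyl-4-(triethylsiloxy)chroman | CC[Si](CC)(CC)OC1[C@@H](C)[C@@H](C)Oc2c1c(O[Si](C(C)C)(C(C)C)C(C)C)c(C[C@H]3C[C@@H](C(C)=C)C3(C)C)c(O[Si](C(C)C)(C(C)C)C(C)C)c2[C@@H](CC(=O)OC)c4ccccc4
F7 | step 16 | cis-2,3-dimethylchroman-4-ol | OC1[C@@H](C)[C@@H](C)Oc2c1c(O[Si](C(C)C)(C(C)C)C(C)C)c(C[C@H]3C[C@@H](C(C)=C)C3(C)C)c(O[Si](C(C)C)(C(C)C)C(C)C)c2[C@@H](CC(=O)OC)c4ccccc4
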